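The 2H-pyran ring is disconnected at O1–C8a and C3–C4 (chromene numbering). The arene partner is a 2-fluorobenzaldehyde: its formyl carbon is C4 and its C–F carbon is C8a, which lies para to the C6 isobutyryl ketone. The other partner is the C,O-dianion LiCH2–CMe2–OLi. In one pot the carbanion (C3) adds to the aldehyde and the tertiary alkoxide (O1) displaces fluoride, closing the oxygen ring. Acid then dehydrates C4–OH to the C3=C4 alkene and frees the phenols. C8, the last open arene position, is finally joined through CH2 to C3 of the 4-hydroxy-2-pyrone.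

Key step: step 4

Remark: compound 12 is taken as a purchasable silyl enol ether of pentan-3-one; either alkene geometry should give the same pyrone.

Step 1
Reactants: 1 5-fluorobenzene-1,3-diol
Product: 2 1-fluoro-3,5-bis(methoxymethoxy)benzene
Conditions: MOMCl, i-Pr2NEt, CH2Cl2, 0 °C → rt
Reagents that add atoms: chloromethyl methyl ether (MOMCl) COCCl
Why: Double O-alkylation of the phenols (Williamson-type MOM ether formation) should install two acid-labile groups that also act as ortho-directing groups in step 2.

Step 2
Reactants: 2 1-fluoro-3,5-bis(methoxymethoxy)benzene; 3 2-methylpropanal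
Product: 5 2-fluoro-5-(1-hydroxy-2-methylpropyl)-4,6-bis(methoxymethoxy)benzaldehyde (racemic), via lithium alkoxide 4 (not isolated)
Conditions: n-BuLi, THF, −20 °C; 3, −78 °C; s-BuLi, TMEDA, −78 °C; DMF, −78 °C → rt; H2O
Reagents that add atoms: N,N-dimethylformamide CN(C)C=O
Why: In this sequential directed ortho-metalation the first lithiation should occur at the carbon flanked by both OMOM groups and 1,2-addition to 3 gives alkoxide 4 (carbinol centre racemic, removed in step 3), after which the second lithiation at a carbon between F and OMOM (the two remaining sites are equivalent) is formylated by DMF.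

Step 3
Reactants: 5 2-fluoro-5-(1-hydroxy-2-methylpropyl)-4,6-bis(methoxymethoxy)benzaldehyde
Product: 6 2-fluoro-4,6-bis(methoxymethoxy)-5-(2-methylpropanoyl)benzaldehyde
Conditions: Dess–Martin periodinane, CH2Cl2, rt
Reagents that add atoms: none
Why: Dess–Martin oxidation of the secondary benzylic alcohol should give the ketone without touching the aldehyde or the MOM ethers.

Step 4
Reactants: 7 1-chloro-2-methylpropan-2-ol; 6 2-fluoro-4,6-bis(methoxymethoxy)-5-(2-methylpropanoyl)benzaldehyde
Product: 10 1-[4-hydroxy-5,7-bis(methoxymethoxy)-2,2-dimethyl-3,4-dihydro-2H-chromen-6-yl]-2-methylpropan-1-one (racemic), via lithio alkoxide 8 (not isolated), via dilithium diolate 9 (not isolated)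
Conditions: 7, n-BuLi, THF, −78 °C; LiC10H8 (lithium naphthalenide, 2 equiv), −78 °C; 6, −78 °C; DMPU, 65 °C; H2O
Reagents that add atoms: none
Why: Chlorine–lithium exchange on the lithium alkoxide of 7 gives the C,O-dianion 8, whose carbanion (C3) adds to the formyl carbon (C4) of 6 at −78 °C to give 9; on warming in THF/DMPU the tertiary alkoxide (O1) attacks C8a and expels fluoride through a Meisenheimer complex that the para C6 ketone stabilises. The closest known reaction types are the 1,2-addition of β-oxido organolithiums to aldehydes and the intramolecular SNAr O-arylation used for chromans, here run as one [3+3] annulation. The six-membered oxygen ring closes by ipso attack of O1 on the arene carbon (addition–elimination), the only ring size open to either alkoxide. The new C4 carbinol centre forms without control as a racemate and is removed in step 5. Chemoselectivity for the aldehyde rests on the ketone being flanked by two ortho substituents and on the low temperature, which also keeps 8 from losing Li2O; fluoride at C8a is the only leaving group on the ring.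

Step 5
Reactants: 10 1-[4-hydroxy-5,7-bis(methoxymethoxy)-2,2-dimethyl-3,4-dihydro-2H-chromen-6-yl]-2-methylpropan-1-one
Product: 11 1-(5,7-dihydroxy-2,2-dimethyl-2H-chromen-6-yl)-2-methylpropan-1-one
Conditions: HCl (3 M aq.), MeOH, 45 °C
Reagents that add atoms: none
Why: Acid should ionise the benzylic C4–OH (cation stabilised by O1 and the ring oxygens) and E1 loss of a C3 proton gives the C3=C4 alkene and erases the C4 stereocentre, while the MOM acetals are solvolysed to the ketone-chelated phenols.

Step 6
Reactants: 12 (Z)-3-(trimethylsilyloxy)pent-2-ene; 13 propanedioyl dichloride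
Product: 14 6-ethyl-4-hydroxy-5-methyl-2H-pyran-2-one
Conditions: Et2O, −78 °C → rt
Reagents that add atoms: none
Why: C-acylation of the silyl enol ether by one acid chloride, then ring closure of the enolised 1,3-diketone oxygen on the second acid chloride (acylation/lactonisation), should give the 4-hydroxy-2-pyrone.

Step 7
Reactants: 14 6-ethyl-4-hydroxy-5-methyl-2H-pyran-2-one; 11 1-(5,7-dihydroxy-2,2-dimethyl-2H-chromen-6-yl)-2-methylpropan-1-one
Product: 17 3-{[5,7-dihydroxy-2,2-dimethyl-6-(2-methylpropanoyl)-2H-chromen-8-yl]methyl}-6-ethyl-4-hydroxy-5-methyl-2H-pyran-2-one, via Mannich base 15 (not isolated), via pyrone methide 16 (not isolated)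
Conditions: Me2N=CH2 I (Eschenmoser's salt), MeCN, rt; then 11, 60 °C
Reagents that add atoms: N,N-dimethylmethyleneiminium iodide (Eschenmoser's salt) C=[N+](C)C.[I-]
Why: Mannich aminomethylation at pyrone C3 gives 15, which loses dimethylamine to the methide 16, and C8 of 11, the only unsubstituted and doubly oxygen-activated arene carbon, should add in a Friedel–Crafts-type conjugate addition (Mannich/methide coupling).

Compound list
1 | 5-fluorobenzene-1,3-diol | Oc1cc(O)cc(F)c1 | starting material
2 | 1-fluoro-3,5-bis(methoxymethoxy)benzene | COCOc1cc(F)cc(OCOC)c1 | intermediate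
3 | 2-methylpropanal | CC(C)C=O | starting material
4 | lithium 1-[4-fluoro-2,6-bis(methoxymethoxy)phenyl]-2-methylpropan-1-olate (racemic) | [Li+].[O-]C(C(C)C)c1c(OCOC)cc(F)cc1OCOC | intermediate
5 | 2-fluoro-5-(1-hydroxy-2-methylpropyl)-4,6-bis(methoxymethoxy)benzaldehyde (racemic) | O=Cc1c(F)cc(OCOC)c(C(O)C(C)C)c1OCOC | intermediate
6 | 2-fluoro-4,6-bis(methoxymethoxy)-5-(2-methylpropanoyl)benzaldehyde | O=Cc1c(F)cc(OCOC)c(C(=O)C(C)C)c1OCOC | intermediate
7 | 1-chloro-2-methylpropan-2-ol | CC(C)(O)CCl | starting material
8 | lithium 1-lithio-2-methylpropan-2-olate | [Li]CC(C)(C)O[Li] | intermediate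
9 | dilithium 1-[2-fluoro-4,6-bis(methoxymethoxy)-5-(2-methylpropanoyl)phenyl]-3-methylbutane-1,3-diolate (racemic) | [Li+].[Li+].[O-]C(CC(C)(C)[O-])c1c(F)cc(OCOC)c(C(=O)C(C)C)c1OCOC | intermediate
10 | 1-[4-hydroxy-5,7-bis(methoxymethoxy)-2,2-dimethyl-3,4-dihydro-2H-chromen-6-yl]-2-methylpropan-1-one (racemic) | CC(C)C(=O)c1c(OCOC)cc2OC(C)(C)CC(O)c2c1OCOC | intermediate
11 | 1-(5,7-dihydroxy-2,2-dimethyl-2H-chromen-6-yl)-2-methylpropan-1-one | CC(C)C(=O)c1c(O)cc2OC(C)(C)C=Cc2c1O | intermediate
12 | (Z)-3-(trimethylsilyloxy)pent-2-ene | C/C=C(/CC)O[Si](C)(C)C | starting material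
13 | propanedioyl dichloride (malonyl dichloride) | O=C(Cl)CC(=O)Cl | starting material
14 | 6-ethyl-4-hydroxy-5-methyl-2H-pyran-2-one | CCc1oc(=O)cc(O)c1C | intermediate
15 | 3-[(dimethylamino)methyl]-6-ethyl-4-hydroxy-5-methyl-2H-pyran-2-one | CCc1oc(=O)c(CN(C)C)c(O)c1C | intermediate
16 | 6-ethyl-5-methyl-3-methylidene-2H-pyran-2,4(3H)-dione | CCC1=C(C)C(=O)C(=C)C(=O)O1 | intermediate
17 | 3-{[5,7-dihydroxy-2,2-dimethyl-6-(2-methylpropanoyl)-2H-chromen-8-yl]methyl}-6-ethyl-4-hydroxy-5-methyl-2H-pyran-2-one | CCc1oc(=O)c(Cc2c(O)c(C(=O)C(C)C)c(O)c3c2OC(C)(C)C=C3)c(O)c1C | target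

Total step count: 7. Longest linear sequence: 6 steps (steps 1, 2, 3, 4, 5 and 7); step 6 is the convergent branch.

Steps most likely to fail

Step 4. Proton transfer from the isobutyryl α-C–H to the alkoxides could turn the para ketone into an enolate, deactivate the ring and stall the fluoride displacement. The dianion could also lose Li2O before it adds, or lithiate the position next to fluorine with loss of LiF. The fallback sets out from 6 and closes the two bonds separately with known chemistry. SNAr of 6 with the sodium alkoxide of 2-methylbut-3-en-2-ol (NaH, THF, 0 °C; fluoride is activated by the ortho formyl and para ketone) should give 2-[(2-methylbut-3-en-2-yl)oxy]-4,6-bis(methoxymethoxy)-5-(2-methylpropanoyl)benzaldehyde F1. Wittig methylenation of the aldehyde (Ph3P=CH2, THF, 0 °C) should give 1-[3-ethenyl-2,6-bis(methoxymethoxy)-4-[(2-methylbut-3-en-2-yl)oxy]phenyl]-2-methylpropan-1-one F2. Ring-closing metathesis (second-generation Grubbs catalyst, CH2Cl2, 40 °C) should give 1-[5,7-bis(methoxymethoxy)-2,2-dimethyl-2H-chromen-6-yl]-2-methylpropan-1-one F3. Cleavage of the MOM ethers (HCl, MeOH) then comes back to the route at 11.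

Step 2. The first metalation could occur next to fluorine instead of between the OMOM groups, the ortho-lithiated fluoroarene could lose LiF if the temperature drifts, and the second metalation could stay incomplete in the presence of the alkoxide. The fallback sets out from 2 and replaces the second metalation by halogenation and exchange. Lithiation of 2 (n-BuLi) and acylation with N-methoxy-N-methyl-2-methylpropanamide should give 1-[4-fluoro-2,6-bis(methoxymethoxy)phenyl]-2-methylpropan-1-one F4. Bromination with NBS (MeCN, 0 °C) at one of the two equivalent free positions should give 1-[3-bromo-4-fluoro-2,6-bis(methoxymethoxy)phenyl]-2-methylpropan-1-one F5. Bromine–magnesium exchange (i-PrMgCl·LiCl, THF, −20 °C, hindered ketone tolerated) and DMF then come back to the route at 6.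

Step 7. The methide could condense with a second pyrone to a methylene-bis-pyrone, or add across the chromene C3=C4 double bond in a hetero-Diels–Alder reaction, before the arene captures it. The fallback sets out from 11 and moves the electrophilic centre to the arene. Aminomethylation of 11 at C8 with Eschenmoser's salt should give 1-{8-[(dimethylamino)methyl]-5,7-dihydroxy-2,2-dimethyl-2H-chromen-6-yl}-2-methylpropan-1-one F6. Heating F6 with 14 (toluene, 100 °C) should release an ortho-quinone methide of the arene that C3 of the pyrone captures, which comes back to the route at 17.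

Further compounds
F1 | step 4 | 2-[(2-methylbut-3-en-2-yl)oxy]-4,6-bis(methoxymethoxy)-5-(2-methylpropanoyl)benzaldehyde | O=Cc1c(OC(C)(C)C=C)cc(OCOC)c(C(=O)C(C)C)c1OCOC
F2 | step 4 | 1-[3-ethenyl-2,6-bis(methoxymethoxy)-4-[(2-methylbut-3-en-2-yl)oxy]phenyl]-2-methylpropan-1-one | C=Cc1c(OC(C)(C)C=C)cc(OCOC)c(C(=O)C(C)C)c1OCOC
F3 | step 4 | 1-[5,7-bis(methoxymethoxy)-2,2-dimethyl-2H-chromen-6-yl]-2-methylpropan-1-one | CC(C)C(=O)c1c(OCOC)cc2OC(C)(C)C=Cc2c1OCOC
F4 | step 2 | 1-[4-fluoro-2,6-bis(methoxymethoxy)phenyl]-2-methylpropan-1-one | CC(C)C(=O)c1c(OCOC)cc(F)cc1OCOC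
F5 | step 2 | 1-[3-bromo-4-fluoro-2,6-bis(methoxymethoxy)phenyl]-2-methylpropan-1-one | CC(C)C(=O)c1c(OCOC)cc(F)c(Br)c1OCOC
F6 | step 7 | 1-{8-[(dimethylamino)methyl]-5,7-dihydroxy-2,2-dimethyl-2H-chromen-6-yl}-2-methylpropan-1-one | CC(C)C(=O)c1c(O)c(CN(C)C)c2OC(C)(C)C=Cc2c1O
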